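Compare amounts in powers of ten: a ratio becomes a difference, and an order in reagent becomes a slope. Two runs start from the same starting material, with the reagent in north twice that in east, and the flask asked about repeats north.

| setting | north | east | flask |
|---|---|---|---|
| starting material | 0.050 M | 0.050 M | 0.050 M |
| reagent | 1.8 equiv | 0.90 equiv | 1.80 equiv |
| remark | the very flask that is asked about, followed so far | run made earlier |  |
| time |  |  | 2.5 d |

| run | time / h | target / % |
|---|---|---|
| north | 2.50 | 19.4 |
| north | 3.00 | 21.7 |
| north | 4.00 | 24.3 |
| north | 5.00 | 27.3 |
| north | 6.00 | 28.6 |
| north | 10.0 | 27.3 |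
| north | 12.0 | 27.1 |
| east | 2.50 | 9.2 |
| east | 4.00 | 12.2 |
| east | 6.00 | 15.1 |
| east | 10.0 | 16.7 |
| east | 15.0 | 14.8 |
| east | 25.0 | 11.3 |
| east | 40.0 | 7.2 |

(readings scatter by 1 percentage point)

1. the moment within 2.5 d at which there is most target
2. the amount of target, in percent of the starting material charged, at that time

Read the two tables across. At 2.50 h, north holds 19.4 % and east 9.2 %. The logarithm of that ratio over the logarithm of the reagent ratio is 1.08, so early on the target follows the reagent roughly in proportion. At 10.0 h, the same sum gives a smaller 0.709, though both figures carry the scatter of the readings.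

Now take the highest reading of each run, 28.6 % against 16.7 %, which gives 0.776. Call this the peak exponent, the logarithm of the ratio of heights over the logarithm of the ratio of reagent; it is an apparent order in reagent, read from two readings.

Since the flask repeats north, my own reckoning puts its height near 28.6 %, somewhere between 6.00 h and 10.0 h. For another charge of reagent, I would move that height by the peak exponent, as an estimate.

The forecast gives 28.5 % at 0.33 d, on the ground that “the flask is a repeat of north”.

The flask reaches 28.9 % at 0.375 d, and both forecast values stand within their margins. The top is broad, with 25.4 % at 0.188 d and 27.6 % at 0.563 d.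

    starting material + reagent ⇌ target (K = 35.0 L mol⁻¹, k = 0.0220 L mol⁻¹ min⁻¹)
    starting material → intermediate A (k = 0.00290 min⁻¹)
    intermediate A ⇌ intermediate B (K = 3.10, k = 0.00730 min⁻¹)
    reagent + intermediate B ⇌ intermediate C (K = 18.0 L mol⁻¹, k = 0.0130 L mol⁻¹ min⁻¹)

Carry the peak exponent from this height to the neighbouring flask with 7.20 equiv of reagent, and it gives 84.7 %. That flask peaks lower, at 64.5 %.

The earlier runs and the new flask were generated by integration with made-up constants; scatter was added.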